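**Retrosynthetic overview**
1. Feature: ring B (C5–C10) carries oxygen at C6 para to C9. The cis carboxyl carbons C12 (on C8) and C11 (on C9) sit on the face of the C10 methyl group. This is the retron of a Diels–Alder union of a 2-silyloxydiene (C7=C6–C5=C10) with a cis-butenedioic dienophile (C8=C9).
2. Ring B is formed first. The (Z)-siloxydiene 8 and the (5S)-menthyloxybutenolide 12 form C7–C8 and C10–C9 and set C8, C9 and C10. C11 and C12 arrive as a lactone acetal, at the acid and aldehyde levels.
3. Ring A is formed second, at C4–C5, by aldol condensation of the unmasked 1,7-diketone. Methyl cuprate addition at C4 and α-face protonation at C5 then give the trans fusion.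
4. Endgame: α-face hydride at C6, trienoyl ester, acetal hydrolysis, then aldehyde-to-acid oxidation at C12.
5. Building blocks: acetylacetone (C5, C6, C7, C10 and its methyl), a chloropropyl dioxolane (C1–C4 and one C4 methyl), furfural (C8, C9, C11, C12), (+)-menthol (auxiliary), sorbaldehyde and malonic acid (acyl chain).

Key step: step 6

Remark (numbering): drimane numbering is used (decalin C1–C10, C11 on C9, C12 on C8); β is the face of the C10 methyl group; the stereocentres are set at C8, C9 and C10 in step 6, at C5 in step 9 and at C6 in step 10.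
Remark (design): the chain terminus is a dioxolane-masked methyl ketone and not a prenyl group, because an alkene and a silyl enol ether are both nucleophiles, because any closure onto C5 of the endocyclic C5=C6 bond must deliver C4 axially (cis-decalone), and because with C12 axial on C8 the trans ketone cannot be counted on as the equilibrium epimer; H5 is therefore brought in last, from the open α face.

**Step 1**
Reactants: 1 acetylacetone
Product: 2 (Z)-4-oxopent-2-en-2-yl triflate (triflate cis to the acetyl group)
Conditions: LiOTf, Et3N, Tf2O, CH2Cl2, 0 °C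
Reagents that add atoms: triflic anhydride, O=S(=O)(OS(=O)(=O)C(F)(F)F)C(F)(F)F
Why: O-sulfonylation of the lithium-chelated, U-shaped enolate of a 1,3-diketone, so that the triflate should end cis to the acetyl group (Z).

**Step 2**
Reactants: 3 2-(3-chloropropyl)-2-methyl-1,3-dioxolane; 2 (Z)-4-oxopent-2-en-2-yl triflate
Product: 6 (3Z)-4-methyl-7-(2-methyl-1,3-dioxolan-2-yl)hept-3-en-2-one, via the alkylmagnesium chloride 4 (not isolated), via the alkylzinc chloride 5 (not isolated)
Conditions: Mg, THF, reflux; ZnCl2, THF, 0 °C; then 2, Pd(dppf)Cl2 (3 mol %), THF, 0 °C to rt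
Reagents that add atoms: magnesium, [Mg] (in 4 only); zinc chloride, Cl[Zn]Cl (in 5 only)
Why: Negishi sp3–sp2 cross-coupling, in which oxidative addition to the vinylogous acyl triflate and reductive elimination go with retention, so the chain takes the place cis to the acetyl group, and the organozinc leaves ketone and ketal untouched.

**Step 3**
Reactants: 6 (3Z)-4-methyl-7-(2-methyl-1,3-dioxolan-2-yl)hept-3-en-2-one
Product: 8 (3Z)-2-(tert-butyldimethylsilyloxy)-4-methyl-7-(2-methyl-1,3-dioxolan-2-yl)hepta-1,3-diene, via the lithium dienolate 7 (not isolated)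
Conditions: LDA, THF, −78 °C; TBSCl, DMPU, −78 to 0 °C
Reagents that add atoms: tert-butyldimethylsilyl chloride, CC(C)(C)[Si](C)(C)Cl; lithium diisopropylamide, [Li+].CC(C)[N-]C(C)C (lithium in 7 only)
Why: Kinetic α′-deprotonation of the methyl ketone gives the cross-conjugated dienolate without touching the C5=C10 geometry, and O-silylation traps it as the 2-silyloxydiene.

**Step 4**
Reactants: 9 furfural
Product: 10 5-hydroxyfuran-2(5H)-one
Conditions: O2, hν, rose bengal (cat.), MeOH, 0 °C
Reagents that add atoms: dioxygen, O=O
Why: Dye-sensitised photooxygenation, in which singlet oxygen adds [4+2] across the furan and methanolysis of the endoperoxide expels the formyl carbon as methyl formate.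

**Step 5**
Reactants: 10 5-hydroxyfuran-2(5H)-one; 11 (+)-menthol
Product: 12 (5S)-5-[(1S,2R,5S)-menthyloxy]furan-2(5H)-one
Conditions: camphorsulfonic acid (cat.), benzene, reflux, Dean–Stark; crystallisation from hexanes, mother liquors re-equilibrated with acid
Reagents that add atoms: none
Why: Acid-catalysed acetalisation of the pseudo-acid, in which the two acetal epimers interconvert under acid and the crystalline (5S) epimer of the d-menthyl series is collected by crystallisation.

**Step 6**
Reactants: 8 (3Z)-siloxydiene; 12 (5S)-menthyloxybutenolide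
Product: 13 ring B cycloadduct (C5=C6 TBS enol ether; C10 with β-methyl and α-[3-(2-methyl-1,3-dioxolan-2-yl)propyl]; cis-fused β-oriented 11,12-lactone; menthyloxy on C12 on the lactone face of H8 and H9)
Conditions: 8 (excess), BHT (trace), CH2Cl2, 13 kbar, 40 °C, Teflon ampoule
Reagents that add atoms: none
Why: Concerted, asynchronous normal-demand [4+2] cycloaddition: the C6 siloxy group and the two alkyl groups on C10 both push the largest HOMO coefficient to C7, which bonds ahead to the butenolide β-carbon (C8) while hindered C10 closes on the α-carbon (C9). The closest known reaction type is the thermal or high-pressure Diels–Alder addition of 2-silyloxybutadienes to 5-alkoxyfuran-2(5H)-ones. Ring B closes as a six-membered carbocycle by suprafacial addition on both partners, which leaves the C5=C6 silyl enol ether and a cis-fused lactone acetal. C8 and C9 are controlled by the acetal stereocentre (C12), the diene adding to the face anti to the menthyloxy group, and their cis relation comes from the ring alkene; C10 is controlled by the (Z)-geometry of C5=C10 together with the endo orientation, which puts the outside methyl cis and the inside chain trans to C11 and C12. The step needs para regiochemistry, anti facial attack, endo orientation and an intact (Z)-diene, secured in turn by the matched donor pattern of 8, the bulky auxiliary, secondary overlap with the lactone carbonyl and neutral conditions. Pressure replaces heat because the large negative activation volume favours the cycloaddition over the 1,5-hydrogen shift open to the inside CH2, and Lewis acids are left out because they would ionise the acetal and divert the diene into stepwise Mukaiyama–Michael addition.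

**Step 7**
Reactants: 13 ring B cycloadduct
Product: 14 monocyclic 1,7-diketone (C6 ketone; 4-oxopentyl chain on C10; lactone menthyl acetal intact)
Conditions: 1 M aq HCl, THF, 0 °C to rt
Reagents that add atoms: water, O
Why: Acid hydrolysis of the two most labile groups, in which the silyl enol ether protonates at C5 and the dialkyl ketal ionises far more readily than the lactone acetal, whose oxocarbenium ion is destabilised by the acyl oxygen.

**Step 8**
Reactants: 14 monocyclic 1,7-diketone
Product: 15 bicyclic 4-methyl Δ4(5)-en-6-one (ring A closed; C10 β-methyl; lactone menthyl acetal intact)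
Conditions: p-TsOH·H2O (10 mol %), benzene, reflux, Dean–Stark
Reagents that add atoms: none
Why: Acid-catalysed intramolecular aldol condensation of a 1,7-diketone (6-enolexo-exo-trig closure of C5 onto C4), in which only this pairing gives a ketol that can lose water, the bridged C3-to-C6 ketol being reversible, and the anhydrous acid medium is the one in which the menthyl acetal was made.

**Step 9**
Reactants: 15 bicyclic Δ4(5)-en-6-one
Product: 17 6-oxo-5α-drimane 11,12-lactone menthyl acetal (trans-decalone), via the lithium enolate 16 (not isolated)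
Conditions: Me2CuLi (from CuI and MeLi), Et2O, −20 to 0 °C; then AcOH, THF, −78 °C; aq NH4Cl work-up, no contact with base
Reagents that add atoms: lithium dimethylcuprate, [Li+].C[Cu-]C (one methyl group; lithium in 16 only)
Why: Gilman conjugate addition to a fixed s-cis alkylidene ketone (pulegone type) completes the C4 gem-dimethyl group and gives the C5=C6 enolate regiospecifically, and its irreversible protonation should come from the α face, anti to the axial C10 and C4β methyl groups, which sets 5α-H.

**Step 10**
Reactants: 17 6-oxo-5α-drimane lactone acetal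
Product: 18 6β-hydroxy-5α-drimane 11,12-lactone menthyl acetal
Conditions: NaBH4, CeCl3·7H2O, MeOH–THF, −40 to 0 °C; aq NaHCO3 quench
Reagents that add atoms: none
Why: Luche-type borohydride reduction, in which hydride reaches C6 from the α face because the β face is closed by the axial C10 methyl, C4β methyl and C12, giving the axial 6β-alcohol, while the cold buffered medium spares the lactone acetal and does not enolise C5.

**Step 11**
Reactants: 19 (2E,4E)-hexa-2,4-dienal; 20 malonic acid
Product: 21 (2E,4E,6E)-octa-2,4,6-trienoic acid
Conditions: pyridine, piperidine (cat.), 90 °C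
Reagents that add atoms: none
Why: Doebner–Knoevenagel condensation with decarboxylation, which forms the new C2=C3 bond with E geometry and leaves the E,E-diene of 19 unchanged.

**Step 12**
Reactants: 21 (2E,4E,6E)-octa-2,4,6-trienoic acid; 18 6β-alcohol
Product: 23 6β-[(2E,4E,6E)-octa-2,4,6-trienoyloxy]-5α-drimane 11,12-lactone menthyl acetal, via the mixed anhydride 22 (not isolated)
Conditions: 2,4,6-Cl3C6H2COCl, Et3N, THF, rt; then 18, DMAP, toluene, 80 °C
Reagents that add atoms: 2,4,6-trichlorobenzoyl chloride, O=C(Cl)c1c(Cl)cc(Cl)cc1Cl (in 22 only)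
Why: Yamaguchi esterification, in which DMAP takes the less hindered trienoyl carbonyl of the mixed anhydride and the acylpyridinium ion acylates the hindered axial alcohol with retention at C6, before C12 is unmasked, so that neither a bridged acetal nor a 12,6-lactone can form.

**Step 13**
Reactants: 23 6β-trienoate lactone menthyl acetal
Product: 24 6β-trienoyloxy-12-hydroxy-11,12-lactone (lactol, both C12 epimers, in equilibrium with the 12-aldehyde 11-acid)
Conditions: TFA–H2O (9:1), CH2Cl2, 0 °C to rt; used crude
Reagents that add atoms: water, O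
Why: Acid hydrolysis of the pseudo-ester acetal releases menthol, the hindered conjugated ester survives, and C8 keeps its configuration because the aldehyde stays masked as the cis-fused lactol.

**Step 14**
Reactants: 24 lactol
Product: 25 (5S,6R,8S,9S,10S)-6-[(2E,4E,6E)-octa-2,4,6-trienoyloxy]drimane-11,12-dioic acid (target)
Conditions: NaClO2, NaH2PO4, 2-methylbut-2-ene, t-BuOH–H2O, 0 °C to rt
Reagents that add atoms: sodium chlorite, [Na+].[O-]Cl=O
Why: Pinnick oxidation of the open aldehyde tautomer at weakly acidic pH, which does not epimerise C8, with the scavenger alkene removing HOCl before it can reach the triene.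

**Compound list**
1 | acetylacetone | CC(=O)CC(C)=O | starting material
2 | (Z)-4-oxopent-2-en-2-yl triflate | CC(=O)/C=C(/C)OS(=O)(=O)C(F)(F)F | intermediate
3 | 2-(3-chloropropyl)-2-methyl-1,3-dioxolane | CC1(CCCCl)OCCO1 | starting material
4 | 3-(2-methyl-1,3-dioxolan-2-yl)propylmagnesium chloride | CC1(CCC[Mg]Cl)OCCO1 | intermediate
5 | 3-(2-methyl-1,3-dioxolan-2-yl)propylzinc chloride | CC1(CCC[Zn]Cl)OCCO1 | intermediate
6 | (3Z)-4-methyl-7-(2-methyl-1,3-dioxolan-2-yl)hept-3-en-2-one | CC(=O)/C=C(/C)CCCC1(C)OCCO1 | intermediate
7 | lithium cross-conjugated dienolate of 6 | [Li+].C=C([O-])/C=C(/C)CCCC1(C)OCCO1 | intermediate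
8 | (3Z)-2-(tert-butyldimethylsilyloxy)-4-methyl-7-(2-methyl-1,3-dioxolan-2-yl)hepta-1,3-diene | C=C(O[Si](C)(C)C(C)(C)C)/C=C(/C)CCCC1(C)OCCO1 | intermediate
9 | furfural | O=Cc1ccco1 | starting material
10 | 5-hydroxyfuran-2(5H)-one | O=C1C=CC(O)O1 | intermediate
11 | (+)-menthol (1S,2R,5S) | O[C@H]1C[C@@H](C)CC[C@@H]1C(C)C | starting material
12 | (5S)-5-[(1S,2R,5S)-menthyloxy]furan-2(5H)-one | O=C1C=C[C@@H](O[C@H]2C[C@@H](C)CC[C@@H]2C(C)C)O1 | intermediate
13 | ring B cycloadduct (C5=C6 TBS enol ether, cis-fused lactone menthyl acetal) | CC(C)(C)[Si](C)(C)OC1=C[C@](C)(CCCC4(C)OCCO4)[C@H]2C(=O)O[C@H](O[C@H]3C[C@@H](C)CC[C@@H]3C(C)C)[C@H]2C1 | intermediate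
14 | monocyclic 1,7-diketone lactone acetal | O=C1C[C@@H]3[C@@H](O[C@H]4C[C@@H](C)CC[C@@H]4C(C)C)OC(=O)[C@@H]3[C@@](C)(CCCC(C)=O)C1 | intermediate
15 | bicyclic 4-methyl Δ4(5)-en-6-one lactone acetal | O=C1C[C@@H]3[C@@H](O[C@H]4C[C@@H](C)CC[C@@H]4C(C)C)OC(=O)[C@@H]3[C@@]2(C)CCCC(C)=C12 | intermediate
16 | lithium C5=C6 enolate with C4 gem-dimethyl group | [Li+].[O-]C1=C2C(C)(C)CCC[C@]2(C)[C@H]3C(=O)O[C@H](O[C@H]4C[C@@H](C)CC[C@@H]4C(C)C)[C@H]3C1 | intermediate
17 | 6-oxo-5α-drimane 11,12-lactone menthyl acetal | O=C1C[C@@H]3[C@@H](O[C@H]4C[C@@H](C)CC[C@@H]4C(C)C)OC(=O)[C@@H]3[C@@]2(C)CCCC(C)(C)[C@H]12 | intermediate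
18 | 6β-hydroxy-5α-drimane 11,12-lactone menthyl acetal | O[C@@H]1C[C@@H]3[C@@H](O[C@H]4C[C@@H](C)CC[C@@H]4C(C)C)OC(=O)[C@@H]3[C@@]2(C)CCCC(C)(C)[C@H]12 | intermediate
19 | (2E,4E)-hexa-2,4-dienal | C/C=C/C=C/C=O | starting material
20 | malonic acid | OC(=O)CC(=O)O | starting material
21 | (2E,4E,6E)-octa-2,4,6-trienoic acid | C/C=C/C=C/C=C/C(=O)O | intermediate
22 | octatrienoic 2,4,6-trichlorobenzoic mixed anhydride | C/C=C/C=C/C=C/C(=O)OC(=O)c1c(Cl)cc(Cl)cc1Cl | intermediate
23 | 6β-trienoate lactone menthyl acetal | C/C=C/C=C/C=C/C(=O)O[C@@H]1C[C@@H]3[C@@H](O[C@H]4C[C@@H](C)CC[C@@H]4C(C)C)OC(=O)[C@@H]3[C@@]2(C)CCCC(C)(C)[C@H]12 | intermediate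
24 | 6β-trienoate 12-hydroxy-11,12-lactone (C12 epimers) | C/C=C/C=C/C=C/C(=O)O[C@@H]1C[C@@H]3C(O)OC(=O)[C@@H]3[C@@]2(C)CCCC(C)(C)[C@H]12 | intermediate
25 | CNP0462207.1 | C/C=C/C=C/C=C/C(=O)O[C@@H]1C[C@H](C(=O)O)[C@H](C(=O)O)[C@@]2(C)CCCC(C)(C)[C@H]12 | target

**Step count**
Total step count: 14. Longest linear sequence: 11 steps (1, 2, 3, 6, 7, 8, 9, 10, 12, 13, 14).

**Steps most likely to fail**

**Step 6.** The s-cis conformer is disfavoured by the inside chain, so the cycloaddition may be too slow. The 1,5-hydrogen shift, loss of endo control at the disubstituted terminus, or silyl transfer after a stepwise Michael addition could then take over.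

The fallback sets out from 6 (through 7) and 12 and returns at 14.
- The lithium dienolate 7 is not silylated but treated with 12 in THF at −78 °C.
- C7 adds to the butenolide β-carbon anti to the menthyloxy group.
- On warming, the lactone enolate (C9) closes on C10 of the (Z)-enone. This is an anionic double Michael addition, the stepwise counterpart of the cycloaddition.
- A proton quench should give the monocyclic 6-keto lactone acetal with the dioxolane chain F1.
- Aqueous HCl in THF then removes the dioxolane to give 14.

**Step 9.** Addition to the tetrasubstituted enone may stall in favour of enolisation, or protonation of the crowded enolate may leak to the β face.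

The fallback sets out from 15 and returns at 17.
- Corey–Chaykovsky cyclopropanation with dimethylsulfoxonium methylide (Me3S(O)I, NaH, DMSO) on the α face, anti to the C10 methyl, should give the 4α,5α-methano-6-ketone F2.
- SmI2 in THF–DMPU with t-BuOH then cleaves the C5–CH2 bond, the one that overlaps with the carbonyl π system.
- The primary radical is reduced to the second C4 methyl group.
- The samarium enolate is protonated from the α face to give 17.

**Step 12.** Acyl transfer to an alcohol that is 1,3-diaxial to the C10 methyl, the C4β methyl and C12 may stall. Prolonged heating with DMAP may erode the triene geometry.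

The fallback sets out from 18 and returns at 23.
- The small diethylphosphonoacetic acid is coupled first (DCC, DMAP, CH2Cl2) to give the 6β-(diethylphosphonoacetate) F3.
- A Horner–Wadsworth–Emmons reaction with 19 (LiCl, DBU, MeCN) builds the E-configured C2′=C3′ bond on the ester already in place and gives 23.

**Further compounds**
F1 | step 6 | monocyclic 6-keto lactone menthyl acetal with dioxolane chain | O=C1C[C@@H]3[C@@H](O[C@H]4C[C@@H](C)CC[C@@H]4C(C)C)OC(=O)[C@@H]3[C@@](C)(CCCC5(C)OCCO5)C1
F2 | step 9 | 4α,5α-methano-4β-methyl-6-ketone lactone menthyl acetal | O=C1C[C@@H]3[C@@H](O[C@H]5C[C@@H](C)CC[C@@H]5C(C)C)OC(=O)[C@@H]3[C@@]2(C)CCC[C@@]4(C)C[C@@]124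
F3 | step 12 | 6β-(diethylphosphonoacetoxy)-5α-drimane lactone menthyl acetal | CCOP(=O)(OCC)CC(=O)O[C@@H]1C[C@@H]3[C@@H](O[C@H]4C[C@@H](C)CC[C@@H]4C(C)C)OC(=O)[C@@H]3[C@@]2(C)CCCC(C)(C)[C@H]12
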